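**Plan**

- Retrosynthesis: the thirteen O-benzyl bonds are cut first, then the two interflavan bonds C4–C8. In the gallocatechin unit, ring C is then cut at O1–C8a, C2–C3 and C4–C4a, leaving 3,4,5-tris(benzyloxy)benzaldehyde, a chiral glycolate lactone and 3,5-bis(benzyloxy)benzyne. Both catechin units come from (+)-catechin.
- Enabling feature: in the gallocatechin unit ring A is 1,3,5-trioxygenated, with O1 on C8a, C4 on the neighbouring C4a and the C5 oxygen beside C4a. A 3-alkoxybenzyne gives exactly this pattern when an alkoxide adds to the carbon remote from the alkoxy group and the aryl anion next to it is acylated. At the dihydroflavonol level (C4=O), C2–C3 is an aldol bond.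
- Forward: (+)-catechin is benzylated, activated at C4 and dimerised (4α→8). A phenol is converted into the aryne precursor. One flask then joins glycolate, aldehyde and aryne to ring C of the top unit (ring A arrives with the aryne, ring B with the aldehyde). The ketal is removed, C4=O is reduced, the C4 cation is coupled to C8 of the dimer, and hydrogenolysis finishes.
- Stereochemistry: C2 and C3 of the middle and bottom units come from (+)-catechin. C2 and C3 of the top unit come from the (5S,6S)-diacetal ring of the glycolate through an anti aldol; this temporary ring is opened in the key step and removed in step 7. Both C4 centres arise by attack on a 2,3-trans flavanyl cation anti to the C3 oxygen.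

Key step: step 6

Assumption: (5S,6S)-5,6-dimethoxy-5,6-dimethyl-1,4-dioxan-2-one is taken as a purchasable butane-2,3-diacetal glycolate, and its lithium enolate is taken to react on the face anti to the axial 5-methoxy group.

**Route**

Step 1
Reactants: 1 (+)-catechin
Product: 2 5,7,3',4'-tetra-O-benzyl-(+)-catechin
Conditions: BnBr, K2CO3, DMF, 0 °C to rt
Reagents that add atoms: benzyl bromide, BrCc1ccccc1
Why: Williamson etherification of the four phenols, which are far more acidic than the C3 alcohol, so the secondary hydroxyl and both stereocentres should stay untouched.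

Step 2
Reactants: 2 5,7,3',4'-tetra-O-benzyl-(+)-catechin
Product: 3 (2R,3S,4S)-5,7,3',4'-tetra-O-benzyl-4-(2-ethoxyethoxy)flavan-3-ol
Conditions: DDQ, 2-ethoxyethanol, CH2Cl2, rt
Reagents that add atoms: 2-ethoxyethanol, CCOCCO
Why: DDQ benzylic oxidation by hydride abstraction at C4, the cation being stabilised by the two ring A oxygens and trapped by the alcohol; the C4 configuration formed here is erased in step 3.

Step 3
Reactants: 3 (2R,3S,4S)-5,7,3',4'-tetra-O-benzyl-4-(2-ethoxyethoxy)flavan-3-ol, 2 5,7,3',4'-tetra-O-benzyl-(+)-catechin (in excess)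
Product: 4 octa-O-benzyl catechin-(4α→8)-catechin
Conditions: TMSOTf (cat.), CH2Cl2, −78 °C; then Et3N
Reagents that add atoms: none
Why: Friedel–Crafts-type arylation of the C4 flavanyl cation by C8 of the nucleophile, which should enter anti to the C3 hydroxyl of the 2,3-trans unit and so give the 3,4-trans (4α) bond; the excess of 2 suppresses chain growth.

Step 4
Reactants: 5 3,5-bis(benzyloxy)phenol
Product: 6 3,5-bis(benzyloxy)-2-bromophenol
Conditions: NBS (1.0 equiv), i-Pr2NH (cat.), CH2Cl2, −78 to 0 °C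
Reagents that add atoms: N-bromosuccinimide, O=C1CCC(=O)N1Br
Why: electrophilic aromatic bromination, with the amine-bound bromine delivered to the position ortho to the free hydroxyl in preference to the more hindered position between the two benzyloxy groups.

Step 5
Reactants: 6 3,5-bis(benzyloxy)-2-bromophenol
Product: 9 3,5-bis(benzyloxy)-2-(trimethylsilyl)phenyl trifluoromethanesulfonate, via aryl trimethylsilyl ether 7 (not isolated), via lithium 2-silylphenoxide 8 (not isolated)
Conditions: HMDS, THF, 65 °C, then evaporation; n-BuLi, THF, −78 °C; Tf2O, −78 °C to rt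
Reagents that add atoms: hexamethyldisilazane, C[Si](C)(C)N[Si](C)(C)C; triflic anhydride, O=S(=O)(OS(=O)(=O)C(F)(F)F)C(F)(F)F
Why: O-silylation, bromine–lithium exchange and retro-Brook rearrangement (1,3 shift of silicon from O to C) should give the phenoxide, which is triflated; the exchange is much faster than any attack on the benzyl ethers at −78 °C.

Step 6
Reactants: 10 (5S,6S)-5,6-dimethoxy-5,6-dimethyl-1,4-dioxan-2-one, 11 3,4,5-tris(benzyloxy)benzaldehyde, 9 3,5-bis(benzyloxy)-2-(trimethylsilyl)phenyl trifluoromethanesulfonate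
Product: 15 (2R,3R)-5,7-bis(benzyloxy)-3-{[(2S)-2-methoxy-3-oxobutan-2-yl]oxy}-2-[3,4,5-tris(benzyloxy)phenyl]chroman-4-one, via lithium dioxanone enolate 12 (not isolated), via lithium aldolate 13 (not isolated), via 3,5-bis(benzyloxy)benzyne 14 (not isolated)
Conditions: LiN(SiMe3)2, THF, −78 °C; 11, −78 °C; then 9, KF, 18-crown-6, −78 to 0 °C; AcOH
Reagents that add atoms: none
Why: Proposed new method: enolate 12 adds to aldehyde 11 through a closed chair transition state to give the anti aldolate 13 (C2–C3); fluoride then releases aryne 14 from 9, the alkoxide of 13 adds to the aryne carbon remote from the benzyloxy group (O1–C8a), the aryl anion formed next to that benzyloxy group attacks the lactone carbonyl (C4–C4a), and the diacetal ring opens with loss of methoxide. The closest known reaction types are the anti aldol of this diacetal glycolate enolate with aromatic aldehydes and the annulation of arynes by ortho-hydroxyaryl esters to xanthones, in which an oxygen nucleophile adds and the aryl anion is acylated by the neighbouring ester; their union in one flask with an aliphatic aldolate is not known. Ring C closes by 6-exo-trig attack of the C4a anion on the C4 carbonyl, and because the alkoxide is used as formed, no proton source stronger than HN(SiMe3)2 competes with this closure. C3 is set by approach of the aldehyde anti to the axial 5-methoxy group of the diacetal ring and C2 by the ring-fixed (E)-enolate geometry (anti aldol, hence 2,3-trans after closure); C3, now α to the ketone, can only drift towards the same, more stable trans isomer. The step needs one orientation of aryne addition, which is secured both by the benzyloxy group beside the triple bond (inductive stabilisation of charge at C4a) and by the fact that only this orientation can close a six-membered ring; it also needs the aldolate to outlast retro-aldol, which the low temperature should allow.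

Step 7
Reactants: 15 (2R,3R)-5,7-bis(benzyloxy)-3-{[(2S)-2-methoxy-3-oxobutan-2-yl]oxy}-2-[3,4,5-tris(benzyloxy)phenyl]chroman-4-one
Product: 16 (2R,3R)-5,7,3',4',5'-penta-O-benzyldihydromyricetin
Conditions: TFA/H2O (9:1), CH2Cl2, 0 °C
Reagents that add atoms: none
Why: acid hydrolysis of the mixed ketal that remains from the diacetal ring; the C3–O bond is not broken, so the configuration should be kept, and aryl benzyl ethers should tolerate brief exposure to cold aqueous TFA.

Step 8
Reactants: 16 (2R,3R)-5,7,3',4',5'-penta-O-benzyldihydromyricetin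
Product: 17 (2R,3S,4R)-5,7-bis(benzyloxy)-2-[3,4,5-tris(benzyloxy)phenyl]chromane-3,4-diol
Conditions: NaBH4, THF/MeOH, 0 °C
Reagents that add atoms: none
Why: hydride reduction of the aryl ketone, expected to give mainly the 3,4-trans diol by axial attack; the C4 configuration is of no consequence because it is ionised in step 9.

Step 9
Reactants: 17 (2R,3S,4R)-5,7-bis(benzyloxy)-2-[3,4,5-tris(benzyloxy)phenyl]chromane-3,4-diol, 4 octa-O-benzyl catechin-(4α→8)-catechin (in excess)
Product: 18 trideca-O-benzyl gallocatechin-(4α→8)-catechin-(4α→8)-catechin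
Conditions: TMSOTf (cat.), 4 Å molecular sieves, CH2Cl2, −78 to −30 °C; then Et3N
Reagents that add atoms: none
Why: acid ionisation of the benzylic C4 hydroxyl gives a cation stabilised by the 5,7-dibenzyloxy ring A, and Friedel–Crafts-type attack by the free C8 of the upper unit of 4, anti to the C3 hydroxyl of the 2,3-trans cation, should set the 3,4-trans (4α) bond.

Step 10
Reactants: 18 trideca-O-benzyl gallocatechin-(4α→8)-catechin-(4α→8)-catechin
Product: 19 gallocatechin-(4α→8)-catechin-(4α→8)-catechin (target)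
Conditions: H2 (1 atm), Pd(OH)2/C, THF/MeOH/H2O, rt
Reagents that add atoms: none
Why: hydrogenolysis of the thirteen benzyl ethers under neutral conditions, which should leave the acid-sensitive interflavan bonds and all stereocentres intact.

**Compound list**

1 | (+)-catechin | Oc1cc(O)c2c(c1)O[C@H](c1ccc(O)c(O)c1)[C@@H](O)C2 | starting material
2 | 5,7,3',4'-tetra-O-benzyl-(+)-catechin | C(c1ccccc1)Oc1cc(OCc3ccccc3)c2c(c1)O[C@H](c1ccc(OCc3ccccc3)c(OCc3ccccc3)c1)[C@@H](O)C2 | intermediate
3 | (2R,3S,4S)-5,7,3',4'-tetra-O-benzyl-4-(2-ethoxyethoxy)flavan-3-ol | C(c1ccccc1)Oc1cc(OCc3ccccc3)c2c(c1)O[C@H](c1ccc(OCc3ccccc3)c(OCc3ccccc3)c1)[C@@H](O)[C@H]2OCCOCC | intermediate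
4 | octa-O-benzyl catechin-(4α→8)-catechin, both 3-hydroxyls free | C(c1ccccc1)Oc1cc(OCc3ccccc3)c2c(c1)O[C@H](c1ccc(OCc3ccccc3)c(OCc3ccccc3)c1)[C@@H](O)[C@@H]2c1c(OCc3ccccc3)cc(OCc3ccccc3)c2c1O[C@H](c1ccc(OCc3ccccc3)c(OCc3ccccc3)c1)[C@@H](O)C2 | intermediate
5 | 3,5-bis(benzyloxy)phenol | Oc1cc(OCc2ccccc2)cc(OCc2ccccc2)c1 | starting material
6 | 3,5-bis(benzyloxy)-2-bromophenol | Oc1cc(OCc2ccccc2)cc(OCc2ccccc2)c1Br | intermediate
7 | [3,5-bis(benzyloxy)-2-bromophenoxy]trimethylsilane | C[Si](C)(C)Oc1cc(OCc2ccccc2)cc(OCc2ccccc2)c1Br | intermediate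
8 | lithium 3,5-bis(benzyloxy)-2-(trimethylsilyl)phenoxide | [Li+].[O-]c1cc(OCc2ccccc2)cc(OCc2ccccc2)c1[Si](C)(C)C | intermediate
9 | 3,5-bis(benzyloxy)-2-(trimethylsilyl)phenyl trifluoromethanesulfonate | O=S(=O)(Oc1cc(OCc2ccccc2)cc(OCc2ccccc2)c1[Si](C)(C)C)C(F)(F)F | intermediate
10 | (5S,6S)-5,6-dimethoxy-5,6-dimethyl-1,4-dioxan-2-one | O=C1CO[C@](C)(OC)[C@@](C)(OC)O1 | starting material
11 | 3,4,5-tris(benzyloxy)benzaldehyde | O=Cc1cc(OCc2ccccc2)c(OCc2ccccc2)c(OCc2ccccc2)c1 | starting material
12 | lithium enolate of 10 | [Li+].[O-]C1=CO[C@](C)(OC)[C@@](C)(OC)O1 | intermediate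
13 | lithium alkoxide of (3R,5S,6S)-3-{(R)-hydroxy[3,4,5-tris(benzyloxy)phenyl]methyl}-5,6-dimethoxy-5,6-dimethyl-1,4-dioxan-2-one (anti aldolate) | [Li+].O=C1[C@@H]([C@H]([O-])c2cc(OCc3ccccc3)c(OCc3ccccc3)c(OCc3ccccc3)c2)O[C@](C)(OC)[C@@](C)(OC)O1 | intermediate
14 | 3,5-bis(benzyloxy)benzyne | C1#CC(OCc2ccccc2)=CC(OCc2ccccc2)=C1 | intermediate
15 | (2R,3R)-5,7-bis(benzyloxy)-3-{[(2S)-2-methoxy-3-oxobutan-2-yl]oxy}-2-[3,4,5-tris(benzyloxy)phenyl]chroman-4-one | C(c1ccccc1)Oc1cc(OCc3ccccc3)c2c(c1)O[C@H](c1cc(OCc3ccccc3)c(OCc3ccccc3)c(OCc3ccccc3)c1)[C@@H](O[C@](C)(OC)C(C)=O)C2=O | intermediate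
16 | (2R,3R)-5,7,3',4',5'-penta-O-benzyldihydromyricetin | C(c1ccccc1)Oc1cc(OCc3ccccc3)c2c(c1)O[C@H](c1cc(OCc3ccccc3)c(OCc3ccccc3)c(OCc3ccccc3)c1)[C@@H](O)C2=O | intermediate
17 | (2R,3S,4R)-5,7-bis(benzyloxy)-2-[3,4,5-tris(benzyloxy)phenyl]chromane-3,4-diol | C(c1ccccc1)Oc1cc(OCc3ccccc3)c2c(c1)O[C@H](c1cc(OCc3ccccc3)c(OCc3ccccc3)c(OCc3ccccc3)c1)[C@@H](O)[C@@H]2O | intermediate
18 | trideca-O-benzyl gallocatechin-(4α→8)-catechin-(4α→8)-catechin | C(c1ccccc1)Oc1cc(OCc3ccccc3)c2c(c1)O[C@H](c1cc(OCc3ccccc3)c(OCc3ccccc3)c(OCc3ccccc3)c1)[C@@H](O)[C@@H]2c1c(OCc3ccccc3)cc(OCc3ccccc3)c2c1O[C@H](c1ccc(OCc3ccccc3)c(OCc3ccccc3)c1)[C@@H](O)[C@@H]2c1c(OCc3ccccc3)cc(OCc3ccccc3)c2c1O[C@H](c1ccc(OCc3ccccc3)c(OCc3ccccc3)c1)[C@@H](O)C2 | intermediate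
19 | gallocatechin-(4α→8)-catechin-(4α→8)-catechin | Oc1cc(O)c2c(c1)O[C@H](c1cc(O)c(O)c(O)c1)[C@@H](O)[C@@H]2c1c(O)cc(O)c2c1O[C@H](c1ccc(O)c(O)c1)[C@@H](O)[C@@H]2c1c(O)cc(O)c2c1O[C@H](c1ccc(O)c(O)c1)[C@@H](O)C2 | target

**Summary**

Total step count: 10. Longest linear sequence: 7 steps (steps 4 to 10, from 5 to 19).

Steps most likely to fail:

1. Step 6. The aldolate may equilibrate by retro-aldol before it meets the aryne, or the aryl anion may be protonated before it is acylated. The fallback uses established dihydroflavonol chemistry; it sets out from 11 and comes back at 16. Commercial 1-[2,4-bis(benzyloxy)-6-hydroxyphenyl]ethanone would be protected (MOMCl, i-Pr2NEt, CH2Cl2) as 1-[2,4-bis(benzyloxy)-6-(methoxymethoxy)phenyl]ethanone F1. Claisen–Schmidt condensation of F1 with 11 (KOH, EtOH/THF) should give (E)-1-[2,4-bis(benzyloxy)-6-(methoxymethoxy)phenyl]-3-[3,4,5-tris(benzyloxy)phenyl]prop-2-en-1-one F2. Juliá–Colonna epoxidation (poly-L-leucine, urea–H2O2, DBU, THF) should give the (αR,βS)-epoxy ketone F3. HCl in MeOH then removes the methoxymethyl group, and the freed phenol opens the epoxide at the benzylic carbon with inversion to give 16, which continues with step 8.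

2. Step 9. The C4 cation may condense with ring A of a second molecule of 17, or attack C6 instead of C8, so that oligomers and positional isomers form. The fallback adds a temporary halogen cap; it sets out from 17 and comes back at 19. Bromination (NBS, CH2Cl2, −20 °C) should give (2R,3S,4R)-5,7-bis(benzyloxy)-8-bromo-2-[3,4,5-tris(benzyloxy)phenyl]chromane-3,4-diol F4, whose ring A can no longer act as nucleophile at C8. Coupling of F4 with a near-equimolar amount of 4 under the acid conditions of step 9 should give the 8-bromo trideca-O-benzyl trimer F5. Hydrogenolysis (H2, Pd(OH)2/C, Et3N, THF/MeOH/H2O) removes bromine and benzyl groups together to give 19.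

3. Step 4. Bromination may occur at the position between the two benzyloxy groups, or twice. The fallback replaces it by directed ortho-metalation; it sets out from 5 and comes back at 9, so that step 5 is bypassed as well. Isopropyl isocyanate (Et3N cat., CH2Cl2) should give 3,5-bis(benzyloxy)phenyl isopropylcarbamate F6. N-Silylation in the flask (TMSOTf, TMEDA), then n-BuLi/TMEDA at −78 °C and TMSCl, should place silicon between the carbamate and a benzyloxy group to give 3,5-bis(benzyloxy)-2-(trimethylsilyl)phenyl isopropylcarbamate F7. Et2NH and DBU in MeCN cleave the carbamate to 3,5-bis(benzyloxy)-2-(trimethylsilyl)phenol F8, which is triflated in the same flask with PhNTf2 to give 9.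

Further compounds
F1 | step 6 | 1-[2,4-bis(benzyloxy)-6-(methoxymethoxy)phenyl]ethanone | CC(=O)c1c(OCOC)cc(OCc2ccccc2)cc1OCc1ccccc1
F2 | step 6 | (E)-1-[2,4-bis(benzyloxy)-6-(methoxymethoxy)phenyl]-3-[3,4,5-tris(benzyloxy)phenyl]prop-2-en-1-one | O=C(/C=C/c1cc(OCc2ccccc2)c(OCc2ccccc2)c(OCc2ccccc2)c1)c1c(OCOC)cc(OCc2ccccc2)cc1OCc1ccccc1
F3 | step 6 | [2,4-bis(benzyloxy)-6-(methoxymethoxy)phenyl]{(2R,3S)-3-[3,4,5-tris(benzyloxy)phenyl]oxiran-2-yl}methanone | O=C(c1c(OCOC)cc(OCc2ccccc2)cc1OCc1ccccc1)[C@@H]1O[C@H]1c1cc(OCc2ccccc2)c(OCc2ccccc2)c(OCc2ccccc2)c1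
F4 | step 9 | (2R,3S,4R)-5,7-bis(benzyloxy)-8-bromo-2-[3,4,5-tris(benzyloxy)phenyl]chromane-3,4-diol | C(c1ccccc1)Oc1cc(OCc3ccccc3)c2c(c1Br)O[C@H](c1cc(OCc3ccccc3)c(OCc3ccccc3)c(OCc3ccccc3)c1)[C@@H](O)[C@@H]2O
F5 | step 9 | 8-bromo trideca-O-benzyl gallocatechin-(4α→8)-catechin-(4α→8)-catechin (bromine on ring A of the gallocatechin unit) | C(c1ccccc1)Oc1cc(OCc3ccccc3)c2c(c1Br)O[C@H](c1cc(OCc3ccccc3)c(OCc3ccccc3)c(OCc3ccccc3)c1)[C@@H](O)[C@@H]2c1c(OCc3ccccc3)cc(OCc3ccccc3)c2c1O[C@H](c1ccc(OCc3ccccc3)c(OCc3ccccc3)c1)[C@@H](O)[C@@H]2c1c(OCc3ccccc3)cc(OCc3ccccc3)c2c1O[C@H](c1ccc(OCc3ccccc3)c(OCc3ccccc3)c1)[C@@H](O)C2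
F6 | step 4 | 3,5-bis(benzyloxy)phenyl isopropylcarbamate | CC(C)NC(=O)Oc1cc(OCc2ccccc2)cc(OCc2ccccc2)c1
F7 | step 4 | 3,5-bis(benzyloxy)-2-(trimethylsilyl)phenyl isopropylcarbamate | CC(C)NC(=O)Oc1cc(OCc2ccccc2)cc(OCc2ccccc2)c1[Si](C)(C)C
F8 | step 4 | 3,5-bis(benzyloxy)-2-(trimethylsilyl)phenol | Oc1cc(OCc2ccccc2)cc(OCc2ccccc2)c1[Si](C)(C)C
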